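**Plan**
- Retrosynthesis: the eleven methyl ethers come off last. Ring A is then cut at the carbon–carbon bond between its carbons 1 and 2, and the three remaining diaryl ether bonds (ring B carbon 4 to ring C carbon 1, ring C carbon 6 to ring D carbon 1, ring D carbon 5 to ring E carbon 1, each ring counted from the carbon whose oxygen points toward ring A) are each cut to a phenol and a bromobenzaldehyde.
- Enabling feature: ring A (carbon 1 carries the ether oxygen to ring B; carbons 2, 4 and 6 carry hydroxyls) is the cyclized form of a 3,5-dioxohexanoate with the aryloxy group on its terminal carbon. That chain can be stored as a 6-(aryloxymethyl)-4-methoxy-2-pyranone, so the crowded ether between ring A and ring B is made as a primary alkyl aryl ether.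
- Forward: rings E and D are joined first, then ring C, then ring B, each by an Ullmann coupling followed by a Dakin-type oxidation that turns the formyl group into the next phenol.
- The ring B phenol is alkylated with 6-(bromomethyl)-4-methoxy-2-pyranone, ring A is closed from the pyranone, and BBr3 frees the hydroxyls.
- Stereochemistry: the target has no stereocentre. The only geometric element, the E double bond of the transient open-chain enoate, is inherited from the pyranone ring.

Key step: step 10

Remark: the bromo aldehydes 2 and 11 are taken as purchasable. "BCDE-aryl" stands for the methylated ring B–C–D–E unit bound through carbon 1 of ring B, 4-{2-[3,4-dimethoxy-5-(3,4,5-trimethoxyphenoxy)phenoxy]-3,4,5-trimethoxyphenoxy}-3,5-dimethoxyphenyl.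

Step 1
Reactants: 1 3,4,5-trimethoxyphenol; 2 3-bromo-4,5-dimethoxybenzaldehyde
Product: 3 3,4-dimethoxy-5-(3,4,5-trimethoxyphenoxy)benzaldehyde
Conditions: CuI (10 mol %), picolinic acid (20 mol %), K3PO4, DMSO, 90 °C, argon
Reagents that add atoms: none
Why: Ullmann diaryl ether synthesis, in which the unhindered, electron-rich phenol 1 should couple readily with a bromide that has a single ortho methoxy group and a formyl group that tolerates the phosphate base.

Step 2
Reactants: 3 3,4-dimethoxy-5-(3,4,5-trimethoxyphenoxy)benzaldehyde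
Product: 5 3,4-dimethoxy-5-(3,4,5-trimethoxyphenoxy)phenol, via aryl formate 4 (not isolated)
Conditions: mCPBA, CH2Cl2, 0 °C to rt; aq. NaHCO3 wash; then K2CO3 (cat.), MeOH, rt
Reagents that add atoms: mCPBA, OOC(=O)c1cccc(Cl)c1
Why: Baeyer–Villiger (Dakin-type) oxidation, in which the aryl group activated by the para methoxy group migrates to give formate 4; the formate keeps the phenol masked until the peracid is washed out and is then cleaved by base-catalysed methanolysis.

Step 3
Reactants: 6 3,4,5-trimethoxybenzaldehyde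
Product: 7 2-bromo-3,4,5-trimethoxybenzaldehyde
Conditions: NBS, CHCl3, reflux
Reagents that add atoms: N-bromosuccinimide, O=C1CCC(=O)N1Br
Why: Electrophilic aromatic bromination; the two free ring positions of 6 are equivalent and activated by ortho and para methoxy groups, so only one monobromide can form.

Step 4
Reactants: 5 3,4-dimethoxy-5-(3,4,5-trimethoxyphenoxy)phenol; 7 2-bromo-3,4,5-trimethoxybenzaldehyde
Product: 8 2-[3,4-dimethoxy-5-(3,4,5-trimethoxyphenoxy)phenoxy]-3,4,5-trimethoxybenzaldehyde
Conditions: CuI (10 mol %), picolinic acid (20 mol %), K3PO4, DMSO, 90 °C, argon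
Reagents that add atoms: none
Why: Ullmann diaryl ether synthesis, in which the ortho formyl group activates the C–Br bond of 7 toward monovalent copper and the phenol 5 has no ortho substituent, which should offset the flanking methoxy group.

Step 5
Reactants: 8 2-[3,4-dimethoxy-5-(3,4,5-trimethoxyphenoxy)phenoxy]-3,4,5-trimethoxybenzaldehyde
Product: 10 2-[3,4-dimethoxy-5-(3,4,5-trimethoxyphenoxy)phenoxy]-3,4,5-trimethoxyphenol, via aryl formate 9 (not isolated)
Conditions: mCPBA, CH2Cl2, 0 °C to rt; aq. NaHCO3 wash; then K2CO3 (cat.), MeOH, rt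
Reagents that add atoms: mCPBA, OOC(=O)c1cccc(Cl)c1
Why: Baeyer–Villiger (Dakin-type) oxidation, in which the ortho aryloxy and para methoxy groups make the ring migrate in preference to hydride, and methanolysis of formate 9 then frees the phenol next to the new diaryl ether.

Step 6
Reactants: 10 2-[3,4-dimethoxy-5-(3,4,5-trimethoxyphenoxy)phenoxy]-3,4,5-trimethoxyphenol; 11 4-bromo-3,5-dimethoxybenzaldehyde
Product: 12 4-{2-[3,4-dimethoxy-5-(3,4,5-trimethoxyphenoxy)phenoxy]-3,4,5-trimethoxyphenoxy}-3,5-dimethoxybenzaldehyde (BCDE-aryl carbaldehyde)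
Conditions: CuI (20 mol %), picolinic acid (40 mol %), K3PO4, DMSO, 100 °C, argon
Reagents that add atoms: none
Why: Ullmann diaryl ether synthesis under the CuI/picolinic acid conditions developed for hindered partners; the para formyl group lowers the electron density at the bromine-bearing carbon between the two methoxy groups, and the phenol 10 has only one ortho substituent.

Step 7
Reactants: 12 4-{2-[3,4-dimethoxy-5-(3,4,5-trimethoxyphenoxy)phenoxy]-3,4,5-trimethoxyphenoxy}-3,5-dimethoxybenzaldehyde
Product: 14 4-{2-[3,4-dimethoxy-5-(3,4,5-trimethoxyphenoxy)phenoxy]-3,4,5-trimethoxyphenoxy}-3,5-dimethoxyphenol (BCDE-aryl phenol), via aryl formate 13 (not isolated)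
Conditions: mCPBA, CH2Cl2, rt to 40 °C; aq. NaHCO3 wash; then K2CO3 (cat.), MeOH, rt
Reagents that add atoms: mCPBA, OOC(=O)c1cccc(Cl)c1
Why: Baeyer–Villiger (Dakin-type) oxidation, in which the para aryloxy group directs aryl migration, as in the known conversion of 3,4,5-trialkoxybenzaldehydes into phenols, and methanolysis of formate 13 gives the ring B phenol.

Step 8
Reactants: 15 4-methoxy-6-methyl-2H-pyran-2-one
Product: 16 6-(bromomethyl)-4-methoxy-2H-pyran-2-one
Conditions: NBS, AIBN (cat.), PhCF3, reflux
Reagents that add atoms: N-bromosuccinimide, O=C1CCC(=O)N1Br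
Why: Wohl–Ziegler bromination; the 6-methyl group is the only allylic-type C–H position, its radical is delocalized over the pyranone, and the low bromine concentration under radical initiation disfavours ionic bromination at ring position 3.

Step 9
Reactants: 14 4-{2-[3,4-dimethoxy-5-(3,4,5-trimethoxyphenoxy)phenoxy]-3,4,5-trimethoxyphenoxy}-3,5-dimethoxyphenol; 16 6-(bromomethyl)-4-methoxy-2H-pyran-2-one
Product: 17 6-[(BCDE-aryloxy)methyl]-4-methoxy-2H-pyran-2-one
Conditions: K2CO3, acetone, rt to 40 °C
Reagents that add atoms: none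
Why: Williamson ether synthesis; SN2 displacement at the primary, allylic-type bromide by the phenoxide of 14, whose oxygen sits on a ring B carbon with two CH neighbours, should be much faster than attack on the pyranone ring under mild carbonate base.

Step 10
Reactants: 17 6-[(BCDE-aryloxy)methyl]-4-methoxy-2H-pyran-2-one
Product: 19 2-(BCDE-aryloxy)-5-methoxybenzene-1,3-diol, via open-chain enoate 18 (not isolated)
Conditions: Mg(OMe)2 (5 equiv), MeOH, reflux, then 110 °C (sealed tube), argon; then 1 M HCl
Reagents that add atoms: none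
Why: Proposed new method: magnesium-bound methoxide adds to the lactone carbonyl of 17 and the ring opens to the magnesium enolate of the E-enoate 18, in which the ester and the chain methylene stay cis; proton exchange in methanol then puts a small share of the enolate on the terminal carbon, which is alpha to the ketone and acidified by the aryloxy group, and this carbon attacks the ester carbon, expels methoxide and forms the bond between carbons 1 and 2 of ring A, after which the 5-methoxycyclohexene-1,3-dione enolizes to the resorcinol 19 with free hydroxyls on ring A carbons 2 and 6. The closest known reactions are the Mg(OMe)2-mediated opening of 6-(acylmethyl)-4-methoxy-2-pyranones with Claisen recyclization to acylphloroglucinols and the base-induced closure of 3,5-dioxohexanoates to phloroglucinol; here the attacking carbon is activated by one carbonyl only and bears an oxygen substituent, which is why the step is a proposal. Ring A closes in a 6-(enolendo)-exo-trig mode and no stereocentre is formed. The selectivity needed is carbon over oxygen acylation: attack by the ketone oxygen only returns 17 and is reversible, a six-carbon chain has no aldol mode, and aromatization of the carbon-acylated product is irreversible, so the equilibria should drain into 19. Magnesium chelation of the 3-methoxy-5-oxo unit folds the chain so that the terminal carbon lies over the ester, the aryloxy group cannot leave by beta-elimination because its neighbouring carbon is the ketone carbon and can carry no carbanion, and the aryl methyl ethers and diaryl ethers are inert to methoxide.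

Step 11
Reactants: 19 2-(BCDE-aryloxy)-5-methoxybenzene-1,3-diol
Product: 20 CNP0154768.0, 2-(4-{2-[3,4-dihydroxy-5-(3,4,5-trihydroxyphenoxy)phenoxy]-3,4,5-trihydroxyphenoxy}-3,5-dihydroxyphenoxy)benzene-1,3,5-triol
Conditions: BBr3 (excess), CH2Cl2, −78 °C to rt, argon; then H2O, 0 °C; isolation with degassed solvents under argon
Reagents that add atoms: none
Why: Lewis-acid ether cleavage, in which BBr3 coordinates each methoxy oxygen and bromide removes the methyl group by SN2 while the diaryl ether bonds, which offer no sp3 carbon, stay intact; hydrolysis of the aryl borates should free all thirteen hydroxyls.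

**Compound list**
1 | 3,4,5-trimethoxyphenol | COc1cc(O)cc(OC)c1OC | starting material
2 | 3-bromo-4,5-dimethoxybenzaldehyde | COc1cc(C=O)cc(Br)c1OC | starting material
3 | 3,4-dimethoxy-5-(3,4,5-trimethoxyphenoxy)benzaldehyde | COc1cc(C=O)cc(Oc2cc(OC)c(OC)c(OC)c2)c1OC | intermediate
4 | 3,4-dimethoxy-5-(3,4,5-trimethoxyphenoxy)phenyl formate | COc1cc(OC=O)cc(Oc2cc(OC)c(OC)c(OC)c2)c1OC | intermediate
5 | 3,4-dimethoxy-5-(3,4,5-trimethoxyphenoxy)phenol | COc1cc(O)cc(Oc2cc(OC)c(OC)c(OC)c2)c1OC | intermediate
6 | 3,4,5-trimethoxybenzaldehyde | COc1cc(C=O)cc(OC)c1OC | starting material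
7 | 2-bromo-3,4,5-trimethoxybenzaldehyde | COc1cc(C=O)c(Br)c(OC)c1OC | intermediate
8 | 2-[3,4-dimethoxy-5-(3,4,5-trimethoxyphenoxy)phenoxy]-3,4,5-trimethoxybenzaldehyde | COc1cc(C=O)c(Oc2cc(OC)c(OC)c(Oc3cc(OC)c(OC)c(OC)c3)c2)c(OC)c1OC | intermediate
9 | 2-[3,4-dimethoxy-5-(3,4,5-trimethoxyphenoxy)phenoxy]-3,4,5-trimethoxyphenyl formate | COc1cc(OC=O)c(Oc2cc(OC)c(OC)c(Oc3cc(OC)c(OC)c(OC)c3)c2)c(OC)c1OC | intermediate
10 | 2-[3,4-dimethoxy-5-(3,4,5-trimethoxyphenoxy)phenoxy]-3,4,5-trimethoxyphenol | COc1cc(O)c(Oc2cc(OC)c(OC)c(Oc3cc(OC)c(OC)c(OC)c3)c2)c(OC)c1OC | intermediate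
11 | 4-bromo-3,5-dimethoxybenzaldehyde | COc1cc(C=O)cc(OC)c1Br | starting material
12 | 4-{2-[3,4-dimethoxy-5-(3,4,5-trimethoxyphenoxy)phenoxy]-3,4,5-trimethoxyphenoxy}-3,5-dimethoxybenzaldehyde | COc1cc(C=O)cc(OC)c1Oc1cc(OC)c(OC)c(OC)c1Oc1cc(OC)c(OC)c(Oc2cc(OC)c(OC)c(OC)c2)c1 | intermediate
13 | 4-{2-[3,4-dimethoxy-5-(3,4,5-trimethoxyphenoxy)phenoxy]-3,4,5-trimethoxyphenoxy}-3,5-dimethoxyphenyl formate | COc1cc(OC=O)cc(OC)c1Oc1cc(OC)c(OC)c(OC)c1Oc1cc(OC)c(OC)c(Oc2cc(OC)c(OC)c(OC)c2)c1 | intermediate
14 | 4-{2-[3,4-dimethoxy-5-(3,4,5-trimethoxyphenoxy)phenoxy]-3,4,5-trimethoxyphenoxy}-3,5-dimethoxyphenol | COc1cc(O)cc(OC)c1Oc1cc(OC)c(OC)c(OC)c1Oc1cc(OC)c(OC)c(Oc2cc(OC)c(OC)c(OC)c2)c1 | intermediate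
15 | 4-methoxy-6-methyl-2H-pyran-2-one | COC1=CC(=O)OC(C)=C1 | starting material
16 | 6-(bromomethyl)-4-methoxy-2H-pyran-2-one | COC1=CC(=O)OC(CBr)=C1 | intermediate
17 | 6-[(4-{2-[3,4-dimethoxy-5-(3,4,5-trimethoxyphenoxy)phenoxy]-3,4,5-trimethoxyphenoxy}-3,5-dimethoxyphenoxy)methyl]-4-methoxy-2H-pyran-2-one | COC1=CC(=O)OC(COc2cc(OC)c(Oc3cc(OC)c(OC)c(OC)c3Oc4cc(OC)c(OC)c(Oc5cc(OC)c(OC)c(OC)c5)c4)c(OC)c2)=C1 | intermediate
18 | methyl (2E)-6-(4-{2-[3,4-dimethoxy-5-(3,4,5-trimethoxyphenoxy)phenoxy]-3,4,5-trimethoxyphenoxy}-3,5-dimethoxyphenoxy)-3-methoxy-5-oxohex-2-enoate | COC(=O)/C=C(/OC)CC(=O)COc1cc(OC)c(Oc2cc(OC)c(OC)c(OC)c2Oc3cc(OC)c(OC)c(Oc4cc(OC)c(OC)c(OC)c4)c3)c(OC)c1 | intermediate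
19 | 2-(4-{2-[3,4-dimethoxy-5-(3,4,5-trimethoxyphenoxy)phenoxy]-3,4,5-trimethoxyphenoxy}-3,5-dimethoxyphenoxy)-5-methoxybenzene-1,3-diol | COc1cc(O)c(Oc2cc(OC)c(Oc3cc(OC)c(OC)c(OC)c3Oc4cc(OC)c(OC)c(Oc5cc(OC)c(OC)c(OC)c5)c4)c(OC)c2)c(O)c1 | intermediate
20 | CNP0154768.0, 2-(4-{2-[3,4-dihydroxy-5-(3,4,5-trihydroxyphenoxy)phenoxy]-3,4,5-trihydroxyphenoxy}-3,5-dihydroxyphenoxy)benzene-1,3,5-triol | Oc1cc(O)c(Oc2cc(O)c(Oc3cc(O)c(O)c(O)c3Oc3cc(O)c(O)c(Oc4cc(O)c(O)c(O)c4)c3)c(O)c2)c(O)c1 | target

**Step count**
Total: 11 steps. Longest linear sequence: 9 steps (steps 1, 2, 4, 5, 6, 7, 9, 10, 11, from 1 and 2).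

**Steps most likely to fail**

Step 10 (proposed new method). The terminal enolate is present only in a small equilibrium share and the beta-methoxy enoate ester is a weak acceptor. Ring closure may therefore stall at the open-chain stage or revert to the pyranone, while slower intermolecular condensations or ester cleavage by adventitious water consume the chain. The fallback gives up the ring construction and makes the ether bond at ring A carbon 1 directly by known Ullmann chemistry of the kind used for phlorethol methyl ethers. It sets out from phenol 14, which has no ortho substituent and is coupled with 2-iodo-1,3,5-trimethoxybenzene (CuI, picolinic acid, K3PO4, DMSO, 100 °C). This should give the dodecamethyl ether 1,3,5-trimethoxy-2-(4-{2-[3,4-dimethoxy-5-(3,4,5-trimethoxyphenoxy)phenoxy]-3,4,5-trimethoxyphenoxy}-3,5-dimethoxyphenoxy)benzene F1. Treatment of F1 with BBr3 as in step 11 returns to the route at the target 20.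

Step 6. Substitution at the bromine-bearing carbon flanked by two methoxy groups may be slow, so that reductive loss of bromine from 11 and oxidative degradation of the electron-rich phenol take over. The fallback leaves copper catalysis for an uncatalysed nucleophilic aromatic substitution. It sets out from phenol 10, which is heated with 4-fluoro-3,5-dimethoxybenzaldehyde and Cs2CO3 in DMSO at 120 °C. The rate-limiting addition para to the formyl group is less sensitive to the flanking methoxy groups when fluoride is the leaving group. The product is aldehyde 12, where the fallback rejoins the route, and no new compound arises (entry F0).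

Step 11. Cleavage of the last of eleven methyl ethers may remain incomplete, and the free polyphenol may be lost to air oxidation during isolation. The fallback changes the end game to capture, purification and release. It sets out from 19: the crude product of the BBr3 treatment is acetylated at once (Ac2O, pyridine, DMAP) to the tridecaacetate 2-(4-{2-[3,4-diacetoxy-5-(3,4,5-triacetoxyphenoxy)phenoxy]-3,4,5-triacetoxyphenoxy}-3,5-diacetoxyphenoxy)benzene-1,3,5-triyl triacetate F2. F2 is stable in air and can be purified on silica, and fractions that still hold methyl ethers can be returned to BBr3. Acid-catalysed methanolysis (HCl in degassed MeOH, argon) then releases the target 20, where the fallback rejoins the route.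

**Further compounds**
F1 | step 10 | 1,3,5-trimethoxy-2-(4-{2-[3,4-dimethoxy-5-(3,4,5-trimethoxyphenoxy)phenoxy]-3,4,5-trimethoxyphenoxy}-3,5-dimethoxyphenoxy)benzene | COc1cc(OC)c(Oc2cc(OC)c(Oc3cc(OC)c(OC)c(OC)c3Oc4cc(OC)c(OC)c(Oc5cc(OC)c(OC)c(OC)c5)c4)c(OC)c2)c(OC)c1
F0 | step 6 | none | none
F2 | step 11 | 2-(4-{2-[3,4-diacetoxy-5-(3,4,5-triacetoxyphenoxy)phenoxy]-3,4,5-triacetoxyphenoxy}-3,5-diacetoxyphenoxy)benzene-1,3,5-triyl triacetate | CC(=O)Oc1cc(OC(C)=O)c(Oc2cc(OC(C)=O)c(Oc3cc(OC(C)=O)c(OC(C)=O)c(OC(C)=O)c3Oc3cc(OC(C)=O)c(OC(C)=O)c(Oc4cc(OC(C)=O)c(OC(C)=O)c(OC(C)=O)c4)c3)c(OC(C)=O)c2)c(OC(C)=O)c1
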